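## Retrosynthetic overview

1. Quinone ⇐ 3-heneicosyl-5-methoxy-2-methylphenol: the second quinone oxygen goes in last, para to the phenol OH, as in the hydroxylation that ends the biosynthesis.
2. Phenol ⇐ linear tetraketide acid (docosanoyl starter, one methylmalonate, two malonates; C3 oxygen already a methyl ether; C1 = CO2H, C7 = ketone carrying the chain). C2→C7 aldol, aromatisation and loss of C1 as CO2 form the only ring, once.
3. Tetraketide ⇐ its lactone, a 6-substituted 4-methoxy-2-pyrone. Cutting C6–C7 (Claisen) and C6–CH3 (enolate methylation) leaves 4-methoxy-6-methyl-2-pyrone, methyl docosanoate and MeI, joined in one flask.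
4. Order: chain assembly → benzene ring (aldol/decarboxylation) → quinone. The pyrone ring is bought and consumed; it fixes the OMe position, so no selective O-methylation is needed.

Assumption: the target has no stereocentre and no stereogenic double bond, so the structure given is its only stereoisomer; the side chain is read as n-heneicosyl (C21).

## Route

Step 1
Reactants: 1 4-methoxy-6-methyl-2H-pyran-2-one; 2 methyl docosanoate
Product: 6 rac-4-methoxy-6-(3-oxotetracosan-2-yl)-2H-pyran-2-one, via lithiated pyrone 3 (not isolated), via unmethylated ketopyrone 4 (not isolated), via lithium enolate 5 (not isolated)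
Conditions: LiN(iPr)2 (2.1 equiv), 1 (2.1 equiv), THF, −78 °C; 2 (1.0 equiv), −78 → −20 °C; then DMPU, MeI (1.3 equiv), −20 °C → rt; aq. NH4Cl (one equivalent of 1 is regenerated and recovered)
Reagents that add atoms: iodomethane (MeI), CI
Why: Vinylogous Claisen condensation followed by enolate C-alkylation: the extended enolate 3 at the 6-methyl group acylates ester 2, the more acidic ketopyrone 4 is deprotonated at once by the second equivalent of 3, and the doubly stabilised enolate 5 is methylated by soft MeI at the carbon between ketone and pyrone; the new stereocentre is racemic and is erased on aromatisation in step 2.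

Step 2
Reactants: 6 rac-4-methoxy-6-(3-oxotetracosan-2-yl)-2H-pyran-2-one
Product: 9 3-heneicosyl-5-methoxy-2-methylphenol, via open-chain tetraketide acid 7 (not isolated), via hydroxybenzoic acid 8 (not isolated)
Conditions: KOH (6 equiv), 1,4-dioxane/H2O (3:1), 85 °C, N2; then 6 M HCl to pH 1, 90 °C
Reagents that add atoms: none
Why: Biomimetic polyketide cyclisation (pyrone ring opening, intramolecular aldol condensation, decarboxylation): hydroxide opens the lactone to carboxylate 7, whose C1 can no longer undergo Claisen closure, so the vinylogous enolate formed by loss of a C4 proton attacks the C7 ketone through C2, loss of water and enolisation give aromatic acid 8, and on acidification this electron-rich 2,6-disubstituted 4-hydroxybenzoic acid is protonated at the ipso carbon and loses CO2 as orsellinic acid does; no stereocentre remains.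

Step 3
Reactants: 9 3-heneicosyl-5-methoxy-2-methylphenol
Product: 10 3-heneicosyl-5-methoxy-2-methylcyclohexa-2,5-diene-1,4-dione (CNP0104330.0)
Conditions: (KSO3)2NO (3 equiv), Bu4NHSO4 (cat.), CH2Cl2/aq. KH2PO4 (pH 6), rt
Reagents that add atoms: potassium nitrosodisulfonate (Fremy's salt, (KSO3)2NO), [K+].[K+].[O]N(S(=O)(=O)[O-])S(=O)(=O)[O-]
Why: Teuber oxidation: one nitrosodisulfonate radical abstracts the phenolic hydrogen, a second couples at the free para carbon, and loss of imidodisulfonate gives the para-quinone, as 3-methoxy-5-alkylphenols give 2-methoxy-6-alkyl-1,4-benzoquinones; the ortho methyl blocks one ortho site, the methoxy group survives at pH 6, and no stereocentre is formed.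

## Compound list

1 | 4-methoxy-6-methyl-2H-pyran-2-one | COC1=CC(=O)OC(C)=C1 | starting material
2 | methyl docosanoate | CCCCCCCCCCCCCCCCCCCCCC(=O)OC | starting material
3 | [(4-methoxy-2-oxo-2H-pyran-6-yl)methyl]lithium (lithiated pyrone) | [Li]CC1=CC(OC)=CC(=O)O1 | intermediate
4 | 4-methoxy-6-(2-oxotricosyl)-2H-pyran-2-one (unmethylated ketopyrone) | CCCCCCCCCCCCCCCCCCCCCC(=O)CC1=CC(OC)=CC(=O)O1 | intermediate
5 | lithium (1Z)-1-(4-methoxy-2-oxo-2H-pyran-6-yl)tricos-1-en-2-olate (lithium enolate) | CCCCCCCCCCCCCCCCCCCCC/C(O[Li])=C/C1=CC(OC)=CC(=O)O1 | intermediate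
6 | rac-4-methoxy-6-(3-oxotetracosan-2-yl)-2H-pyran-2-one | CCCCCCCCCCCCCCCCCCCCCC(=O)C(C)C1=CC(OC)=CC(=O)O1 | intermediate
7 | (2E)-3-methoxy-6-methyl-5,7-dioxooctacos-2-enoic acid (racemic at C6; present as its potassium salt) | OC(=O)/C=C(/OC)CC(=O)C(C)C(=O)CCCCCCCCCCCCCCCCCCCCC | intermediate
8 | 2-heneicosyl-4-hydroxy-6-methoxy-3-methylbenzoic acid | CCCCCCCCCCCCCCCCCCCCCc1c(C)c(O)cc(OC)c1C(=O)O | intermediate
9 | 3-heneicosyl-5-methoxy-2-methylphenol | CCCCCCCCCCCCCCCCCCCCCc1cc(OC)cc(O)c1C | intermediate
10 | 3-heneicosyl-5-methoxy-2-methylcyclohexa-2,5-diene-1,4-dione | CCCCCCCCCCCCCCCCCCCCCC1=C(C)C(=O)C=C(OC)C1=O | target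

## Step count and risks

Total steps: 3. Longest linear sequence: 3.

Most likely to fail, in order:

**Step 2.** The risks are retro-Claisen cleavage of the 2-methyl-1,3-diketone by hydroxide, loss of the enol-ether methyl by addition–elimination, and a slow aldol onto the hindered C7 ketone. The fallback sets out from 6 and is a hydroxide-free, magnesium-templated cyclisation at the ester oxidation level. Mg(OMe)2 in MeOH/THF at reflux opens the lactone with methoxide, the chelated diketonate is shielded from cleavage, and the aldol gives methyl 2-heneicosyl-4-hydroxy-6-methoxy-3-methylbenzoate F2. The hindered ester is then cleaved by SN2 demethylation with LiCl in DMF at 150 °C to the lithium salt of 8, and acidification with warming expels CO2. The route is rejoined at 9.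

**Step 1.** The risks are double or O-methylation of enolate 5 and a low-yielding acylation by the long-chain ester. The fallback sets out from 1 and reverses the order of the two C–C bond formations. LiN(iPr)2 then MeI in THF at −78 °C gives 6-ethyl-4-methoxy-2H-pyran-2-one F1. Its lithiated methylene carbon (2 equiv of F1 and of LiN(iPr)2, THF, −78 °C) is acylated with 2, so the methyl branch is already in place and no alkylation of a ketopyrone enolate is needed. NH4Cl quench rejoins the route at 6.

**Step 3.** The risks are the two-phase reaction of a waxy phenol, some ortho-quinone and over-oxidation. The fallback sets out from 9 and replaces the radical oxidation by a homogeneous two-electron oxidation to a masked quinone. PhI(OAc)2 (2.2 equiv) in MeOH/CH2Cl2 at 0 °C, with methanol capturing the phenoxonium ion twice at the para carbon, gives the quinone monoketal 3-heneicosyl-4,4,5-trimethoxy-2-methylcyclohexa-2,5-dien-1-one F3. Hydrolysis of the ketal with dilute aqueous HCl in THF rejoins the route at 10.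

## Further compounds

F1 | step 1 | 6-ethyl-4-methoxy-2H-pyran-2-one | CCC1=CC(OC)=CC(=O)O1
F2 | step 2 | methyl 2-heneicosyl-4-hydroxy-6-methoxy-3-methylbenzoate | CCCCCCCCCCCCCCCCCCCCCc1c(C)c(O)cc(OC)c1C(=O)OC
F3 | step 3 | 3-heneicosyl-4,4,5-trimethoxy-2-methylcyclohexa-2,5-dien-1-one | CCCCCCCCCCCCCCCCCCCCCC1=C(C)C(=O)C=C(OC)C1(OC)OC
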